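**Plan**

1. The retrosynthesis cuts C11=C12 and C11'=C12' (two Wittig reactions on the C10 dialdehyde), C6'–C7' (Sonogashira coupling), C6–C7 (acetylide addition to a ring ketone) and, in the trihydroxy ring (ring A, C1–C6), the C1–C2 and C5–C6 bonds together.
2. Ring A arises first, in one [4+2] event. Its oxygens on C3 and C5 stand 1,3 with the methyl on C5, which is the pattern of a pentane-2,4-dione bis(silyl enol ether) used as diene. Its C6 carbinol lies next to the gem-dimethyl C1, which is the pattern of 2-methyl-1-nitroprop-1-ene used as a dimethylketene equivalent; the nitro group is taken out afterwards by a Nef reaction.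
3. The chain is then joined: C6 ketone plus enynol acetylide, hydroalumination and oxidation give the C15 trihydroxy dienal. Ring B comes from actinol via enol triflate and Sonogashira coupling. C15 + C10 gives C25, and C25 + C15 gives C40.
4. Stereochemistry: C5 is formed racemic and is fixed, together with C3, by a ketoreductase. C6 is set by axial acetylide addition under control of C5. C3' comes from (4R,6R)-actinol. The E alkenes come from the enynol, the hydroalumination and Wittig reaction with isomerization.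

Key step: step 2

Assumption: 2-methyl-1-nitroprop-1-ene, (2E)-3-methylpent-2-en-4-yn-1-ol, (4R,6R)-4-hydroxy-2,2,6-trimethylcyclohexan-1-one (actinol) and (2E,4E,6E)-2,7-dimethylocta-2,4,6-trienedial are taken as purchasable.

**Route**

Step 1
Reactants: 1 pentane-2,4-dione
Product: 3 (3Z)-2,4-bis(triethylsilyloxy)penta-1,3-diene, via (3Z)-4-(triethylsilyloxy)pent-3-en-2-one 2 (not isolated)
Conditions: Et3SiOTf (2.2 equiv), Et3N (2.6 equiv), Et2O, 0 °C to rt
Reagents that add atoms: triethylsilyl trifluoromethanesulfonate, CC[Si](CC)(CC)OS(=O)(=O)C(F)(F)F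
Why: Soft enolization and O-silylation of the β-diketone with a silyl triflate and an amine, known for the trimethylsilyl analogue, should give the 1,3-bis(silyloxy)diene; no stereocenter is formed.

Step 2
Reactants: 3 (3Z)-2,4-bis(triethylsilyloxy)penta-1,3-diene; 4 2-methyl-1-nitroprop-1-ene
Product: 6 rac-3,3,5-trimethyl-4-nitro-5-(triethylsilyloxy)cyclohexan-1-one (mixture of diastereomers), via silyl enol ether cycloadduct 5 (not isolated)
Conditions: toluene, 80 °C, sealed tube; then THF, 0.5 M aq. HCl, 0 °C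
Reagents that add atoms: none
Why: This is a normal-electron-demand Diels–Alder reaction that should be strongly asynchronous: the methylene terminus of diene 3, made nucleophilic by both silyloxy groups, bonds to the electrophilic CMe2 carbon of nitroalkene 4 (the later C1–C2 bond), and the methyl- and silyloxy-bearing terminus closes onto the nitro-bearing carbon (the later C5–C6 bond). The closest known reaction type is the cycloaddition of 1-alkoxy-3-silyloxy-1,3-dienes with nitroalkenes used as ketene equivalents. The six-membered ring is closed in the suprafacial [4+2] mode (in the stepwise limit, Michael addition followed by 6-endo-trig attack of the nitronate carbon on the silyloxy enone terminus). Two stereocenters arise, the tertiary silyloxy carbon and the nitro carbon; their relative configuration is not controlled and need not be, because the nitro carbon becomes the C6 carbonyl in step 3 and the tertiary center, formed racemic, is resolved in step 4. The step needs regioselectivity, which the concordant ortho/para directing effects of the two donor groups secure, and chemoselectivity for the carbocycle over the cyclic nitronate of the hetero-Diels–Alder mode, which the absence of a Lewis acid favours. Dilute acid then hydrolyses only the silyl enol ether, the tertiary triethylsilyl ether being much slower to cleave.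

Step 3
Reactants: 6 rac-3,3,5-trimethyl-4-nitro-5-(triethylsilyloxy)cyclohexan-1-one
Product: 8 rac-2,2,6-trimethyl-6-(triethylsilyloxy)cyclohexane-1,4-dione, via potassium nitronate 7 (not isolated)
Conditions: KOtBu (1.05 equiv), THF/MeOH, −78 °C; O3, −78 °C; N2 purge, KH2PO4/K2HPO4 buffer pH 7
Reagents that add atoms: ozone, [O-][O+]=O
Why: Nef reaction in its ozonolytic form: the nitro-bearing CH, far more acidic than the ketone α-CH2, is deprotonated selectively and the C=N bond of the nitronate is cleaved by ozone at low temperature, which should outrun β-elimination of the silyloxy group; the nitro-bearing stereocenter is erased.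

Step 4
Reactants: 8 rac-2,2,6-trimethyl-6-(triethylsilyloxy)cyclohexane-1,4-dione
Product: 9 (4S,6S)-4-hydroxy-2,2,6-trimethyl-6-(triethylsilyloxy)cyclohexan-1-one
Conditions: ketoreductase (NADPH-dependent, picked from a screening panel), NADP+ (cat.), propan-2-ol, DMSO (5% v/v), KH2PO4/K2HPO4 buffer pH 7, 30 °C; chromatography
Reagents that add atoms: none
Why: Enzymatic ketone reduction by a ketoreductase (alcohol dehydrogenase class): only the unhindered C4 carbonyl should react, the C1 carbonyl being flanked by two fully substituted carbons, and the enzyme is chosen so that the (6S)-enantiomer is reduced to the (4S) cis-hydroxy ether while the (6R)-enantiomer is left or gives the separable trans diastereomer, which sets C3 and fixes the absolute configuration at C5 of the target.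

Step 5
Reactants: 9 (4S,6S)-4-hydroxy-2,2,6-trimethyl-6-(triethylsilyloxy)cyclohexan-1-one
Product: 10 (4S,6S)-2,2,6-trimethyl-4,6-bis(triethylsilyloxy)cyclohexan-1-one
Conditions: Et3SiCl, imidazole, DMF, 0 °C to rt
Reagents that add atoms: chlorotriethylsilane, CC[Si](Cl)(CC)CC
Why: Standard silylation of the secondary alcohol; it makes both oxygens bulky, non-chelating groups that should stay equatorial in step 6, and no stereocenter is touched.

Step 6
Reactants: 10 (4S,6S)-2,2,6-trimethyl-4,6-bis(triethylsilyloxy)cyclohexan-1-one; 11 (2E)-3-methylpent-2-en-4-yn-1-ol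
Product: 13 (1R,2S,4S)-1-[(3E)-5-hydroxy-3-methylpent-3-en-1-yn-1-yl]-2,6,6-trimethyl-2,4-bis(triethylsilyloxy)cyclohexan-1-ol, via dilithium enynolate 12 (not isolated)
Conditions: 11 (2.5 equiv), n-BuLi (5.0 equiv), THF, −78 to −20 °C; then 10, −78 to 0 °C; H2O
Reagents that add atoms: none
Why: 1,2-Addition of a lithium acetylide to a ketone that cannot enolize; in the chair with both silyloxy groups equatorial the methyls on C2 and C6 are syn-axial and shield one face, so the acetylide should enter axially from the other face, anti to the C6 methyl, which places the new hydroxyl trans to the C6 silyloxy group (C6 of the target).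

Step 7
Reactants: 13 (1R,2S,4S)-1-[(3E)-5-hydroxy-3-methylpent-3-en-1-yn-1-yl]-2,6,6-trimethyl-2,4-bis(triethylsilyloxy)cyclohexan-1-ol
Product: 14 (1S,2S,4S)-1-[(1E,3E)-5-hydroxy-3-methylpenta-1,3-dien-1-yl]-2,6,6-trimethyl-2,4-bis(triethylsilyloxy)cyclohexan-1-ol
Conditions: NaAlH2(OCH2CH2OMe)2 (4 equiv), THF, 0 °C to rt; aq. potassium sodium tartrate
Reagents that add atoms: none
Why: Hydroxyl-directed trans-hydroalumination of the propargylic alcohol, followed by protonolysis, should give the (E)-C7=C8 alkene only; the existing alkene and the silyl ethers are inert.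

Step 8
Reactants: 14 (1S,2S,4S)-1-[(1E,3E)-5-hydroxy-3-methylpenta-1,3-dien-1-yl]-2,6,6-trimethyl-2,4-bis(triethylsilyloxy)cyclohexan-1-ol
Product: 15 (1S,2S,4S)-1-[(1E,3E)-5-hydroxy-3-methylpenta-1,3-dien-1-yl]-2,6,6-trimethylcyclohexane-1,2,4-triol
Conditions: Bu4NF (3 equiv), THF, 0 °C to rt
Reagents that add atoms: none
Why: Fluoride-induced desilylation removes both triethylsilyl ethers under non-acidic conditions, which spares the tertiary allylic alcohol.

Step 9
Reactants: 15 (1S,2S,4S)-1-[(1E,3E)-5-hydroxy-3-methylpenta-1,3-dien-1-yl]-2,6,6-trimethylcyclohexane-1,2,4-triol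
Product: 16 (2E,4E)-3-methyl-5-[(1S,2S,4S)-1,2,4-trihydroxy-2,6,6-trimethylcyclohexyl]penta-2,4-dienal
Conditions: MnO2 (activated, excess), CH2Cl2, rt
Reagents that add atoms: none
Why: Allylic oxidation with MnO2 is selective for the primary dienylic alcohol over the saturated secondary and the tertiary hydroxyls.

Step 10
Reactants: 17 (4R,6R)-4-hydroxy-2,2,6-trimethylcyclohexan-1-one
Product: 18 (4R,6R)-4-(tert-butyldimethylsilyloxy)-2,2,6-trimethylcyclohexan-1-one
Conditions: t-BuMe2SiCl, imidazole, DMF, rt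
Reagents that add atoms: tert-butyldimethylsilyl chloride, CC(C)(C)[Si](C)(C)Cl
Why: Standard silyl protection of the secondary alcohol, needed for the enolate chemistry of step 11; C3' of the target is taken unchanged from the chiral pool.

Step 11
Reactants: 18 (4R,6R)-4-(tert-butyldimethylsilyloxy)-2,2,6-trimethylcyclohexan-1-one
Product: 20 (4R)-4-(tert-butyldimethylsilyloxy)-2,6,6-trimethylcyclohex-1-en-1-yl trifluoromethanesulfonate, via potassium enolate 19 (not isolated)
Conditions: KN(SiMe3)2, THF, −78 °C; then PhNTf2, −78 °C to rt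
Reagents that add atoms: N-phenylbis(trifluoromethanesulfonimide), O=S(=O)(N(c1ccccc1)S(=O)(=O)C(F)(F)F)C(F)(F)F
Why: Enol triflate formation; the ketone has a single α-hydrogen, so only the tetrasubstituted enolate can form, and O-triflation gives the C5'=C6' alkene while the silyloxy center is untouched.

Step 12
Reactants: 20 (4R)-4-(tert-butyldimethylsilyloxy)-2,6,6-trimethylcyclohex-1-en-1-yl trifluoromethanesulfonate; 11 (2E)-3-methylpent-2-en-4-yn-1-ol
Product: 21 (2E)-5-[(4R)-4-(tert-butyldimethylsilyloxy)-2,6,6-trimethylcyclohex-1-en-1-yl]-3-methylpent-2-en-4-yn-1-ol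
Conditions: PdCl2(PPh3)2 (5 mol %), CuI (10 mol %), Et3N, DMF, rt to 50 °C
Reagents that add atoms: none
Why: Sonogashira coupling of a cyclohexenyl triflate with the terminal alkyne forms the C6'–C7' bond; the E geometry of the enynol is carried over.

Step 13
Reactants: 21 (2E)-5-[(4R)-4-(tert-butyldimethylsilyloxy)-2,6,6-trimethylcyclohex-1-en-1-yl]-3-methylpent-2-en-4-yn-1-ol
Product: 22 (1R)-4-[(3E)-5-hydroxy-3-methylpent-3-en-1-yn-1-yl]-3,5,5-trimethylcyclohex-3-en-1-ol
Conditions: Bu4NF, THF, rt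
Reagents that add atoms: none
Why: Fluoride desilylation frees the ring hydroxyl before the acidic phosphonium salt formation.

Step 14
Reactants: 22 (1R)-4-[(3E)-5-hydroxy-3-methylpent-3-en-1-yn-1-yl]-3,5,5-trimethylcyclohex-3-en-1-ol
Product: 23 {(2E)-5-[(4R)-4-hydroxy-2,6,6-trimethylcyclohex-1-en-1-yl]-3-methylpent-2-en-4-yn-1-yl}triphenylphosphonium bromide
Conditions: PPh3·HBr, MeOH, rt
Reagents that add atoms: triphenylphosphine hydrobromide, [Br-].c1ccccc1[PH+](c1ccccc1)c1ccccc1
Why: Phosphonium salt formation from an allylic alcohol through the allylic cation, the standard entry to carotenoid Wittig salts; the phosphine attacks the primary terminus and the secondary ring alcohol does not ionize.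

Step 15
Reactants: 23 {(2E)-5-[(4R)-4-hydroxy-2,6,6-trimethylcyclohex-1-en-1-yl]-3-methylpent-2-en-4-yn-1-yl}triphenylphosphonium bromide; 24 (2E,4E,6E)-2,7-dimethylocta-2,4,6-trienedial
Product: 26 (2E,4E,6E,8E,10E)-13-[(4R)-4-hydroxy-2,6,6-trimethylcyclohex-1-en-1-yl]-2,7,11-trimethyltrideca-2,4,6,8,10-pentaen-12-ynal, via phosphorus ylide 25 (not isolated)
Conditions: 24 (3 equiv), NaOMe, MeOH/CH2Cl2, 0 °C to rt; then heptane, 80 °C
Reagents that add atoms: none
Why: Wittig olefination with the dialdehyde in excess should stop at mono-olefination; the new C11'=C12' bond forms as an E/Z mixture whose hindered Z isomer should isomerize to E on warming.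

Step 16
Reactants: 26 (2E,4E,6E,8E,10E)-13-[(4R)-4-hydroxy-2,6,6-trimethylcyclohex-1-en-1-yl]-2,7,11-trimethyltrideca-2,4,6,8,10-pentaen-12-ynal
Product: 27 (2E,4E,6E,8E,10E)-13-[(4R)-4-hydroxy-2,6,6-trimethylcyclohex-1-en-1-yl]-2,7,11-trimethyltrideca-2,4,6,8,10-pentaen-12-yn-1-ol
Conditions: NaBH4, MeOH/CH2Cl2, 0 °C
Reagents that add atoms: none
Why: Borohydride 1,2-reduction of the polyenal gives the allylic alcohol without touching the polyene or the alkyne.

Step 17
Reactants: 27 (2E,4E,6E,8E,10E)-13-[(4R)-4-hydroxy-2,6,6-trimethylcyclohex-1-en-1-yl]-2,7,11-trimethyltrideca-2,4,6,8,10-pentaen-12-yn-1-ol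
Product: 28 {(2E,4E,6E,8E,10E)-13-[(4R)-4-hydroxy-2,6,6-trimethylcyclohex-1-en-1-yl]-2,7,11-trimethyltrideca-2,4,6,8,10-pentaen-12-yn-1-yl}triphenylphosphonium bromide
Conditions: PPh3·HBr, MeOH/CH2Cl2, 0 °C to rt
Reagents that add atoms: triphenylphosphine hydrobromide, [Br-].c1ccccc1[PH+](c1ccccc1)c1ccccc1
Why: Phosphonium salt formation through the polyenylic cation, as in step 14; the acid is kept away from the acid-sensitive trihydroxy fragment by placing the phosphonium group on this half.

Step 18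
Reactants: 28 the C25 phosphonium bromide of step 17; 16 (2E,4E)-3-methyl-5-[(1S,2S,4S)-1,2,4-trihydroxy-2,6,6-trimethylcyclohexyl]penta-2,4-dienal
Product: 30 (3S,5S,6S,3'R)-7',8'-didehydro-5,6-dihydro-β,β-carotene-3,5,6,3'-tetrol (the target), via C25 ylide 29 (not isolated)
Conditions: NaOMe (3 equiv), MeOH/CH2Cl2, 0 °C to rt, dark, argon; then EtOAc, 60 °C
Reagents that add atoms: none
Why: Wittig olefination joins C11 to C12 under basic conditions that the free hydroxyls tolerate; the hindered (11Z) isomer should isomerize to all-E on gentle warming, and no stereocenter is touched.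

**Compound list**

1 | pentane-2,4-dione | CC(=O)CC(C)=O | starting material
2 | (3Z)-4-(triethylsilyloxy)pent-3-en-2-one | CC(=O)/C=C(/C)O[Si](CC)(CC)CC | intermediate (not isolated)
3 | (3Z)-2,4-bis(triethylsilyloxy)penta-1,3-diene | C=C(O[Si](CC)(CC)CC)/C=C(/C)O[Si](CC)(CC)CC | intermediate
4 | 2-methyl-1-nitroprop-1-ene | CC(C)=C[N+](=O)[O-] | starting material
5 | rac-triethyl{[3,5,5-trimethyl-4-nitro-3-(triethylsilyloxy)cyclohex-1-en-1-yl]oxy}silane (mixture of diastereomers) | CC[Si](CC)(CC)OC1=CC(C)(O[Si](CC)(CC)CC)C([N+](=O)[O-])C(C)(C)C1 | intermediate (not isolated)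
6 | rac-3,3,5-trimethyl-4-nitro-5-(triethylsilyloxy)cyclohexan-1-one (mixture of diastereomers) | CC[Si](CC)(CC)OC1(C)CC(=O)CC(C)(C)C1[N+](=O)[O-] | intermediate
7 | potassium nitronate of 6 | CC[Si](CC)(CC)OC1(C)CC(=O)CC(C)(C)C1=[N+]([O-])[O-].[K+] | intermediate (not isolated)
8 | rac-2,2,6-trimethyl-6-(triethylsilyloxy)cyclohexane-1,4-dione | CC[Si](CC)(CC)OC1(C)CC(=O)CC(C)(C)C1=O | intermediate
9 | (4S,6S)-4-hydroxy-2,2,6-trimethyl-6-(triethylsilyloxy)cyclohexan-1-one | O=C1C(C)(C)C[C@H](O)C[C@]1(C)O[Si](CC)(CC)CC | intermediate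
10 | (4S,6S)-2,2,6-trimethyl-4,6-bis(triethylsilyloxy)cyclohexan-1-one | O=C1C(C)(C)C[C@H](O[Si](CC)(CC)CC)C[C@]1(C)O[Si](CC)(CC)CC | intermediate
11 | (2E)-3-methylpent-2-en-4-yn-1-ol | C#C/C(C)=C/CO | starting material
12 | dilithium salt of 11 (alkoxide and acetylide) | [Li+].[Li+].[C-]#C/C(C)=C/C[O-] | intermediate (not isolated)
13 | (1R,2S,4S)-1-[(3E)-5-hydroxy-3-methylpent-3-en-1-yn-1-yl]-2,6,6-trimethyl-2,4-bis(triethylsilyloxy)cyclohexan-1-ol | OC/C=C(\C)C#C[C@]1(O)C(C)(C)C[C@H](O[Si](CC)(CC)CC)C[C@]1(C)O[Si](CC)(CC)CC | intermediate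
14 | (1S,2S,4S)-1-[(1E,3E)-5-hydroxy-3-methylpenta-1,3-dien-1-yl]-2,6,6-trimethyl-2,4-bis(triethylsilyloxy)cyclohexan-1-ol | OC/C=C(C)/C=C/[C@]1(O)C(C)(C)C[C@H](O[Si](CC)(CC)CC)C[C@]1(C)O[Si](CC)(CC)CC | intermediate
15 | (1S,2S,4S)-1-[(1E,3E)-5-hydroxy-3-methylpenta-1,3-dien-1-yl]-2,6,6-trimethylcyclohexane-1,2,4-triol | OC/C=C(C)/C=C/[C@]1(O)C(C)(C)C[C@H](O)C[C@]1(C)O | intermediate
16 | (2E,4E)-3-methyl-5-[(1S,2S,4S)-1,2,4-trihydroxy-2,6,6-trimethylcyclohexyl]penta-2,4-dienal | O=C/C=C(C)/C=C/[C@]1(O)C(C)(C)C[C@H](O)C[C@]1(C)O | intermediate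
17 | (4R,6R)-4-hydroxy-2,2,6-trimethylcyclohexan-1-one (actinol) | O=C1C(C)(C)C[C@H](O)C[C@H]1C | starting material
18 | (4R,6R)-4-(tert-butyldimethylsilyloxy)-2,2,6-trimethylcyclohexan-1-one | O=C1C(C)(C)C[C@H](O[Si](C)(C)C(C)(C)C)C[C@H]1C | intermediate
19 | potassium (4R)-4-(tert-butyldimethylsilyloxy)-2,6,6-trimethylcyclohex-1-en-1-olate | CC1=C([O-])C(C)(C)C[C@H](O[Si](C)(C)C(C)(C)C)C1.[K+] | intermediate (not isolated)
20 | (4R)-4-(tert-butyldimethylsilyloxy)-2,6,6-trimethylcyclohex-1-en-1-yl trifluoromethanesulfonate | CC1=C(OS(=O)(=O)C(F)(F)F)C(C)(C)C[C@H](O[Si](C)(C)C(C)(C)C)C1 | intermediate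
21 | (2E)-5-[(4R)-4-(tert-butyldimethylsilyloxy)-2,6,6-trimethylcyclohex-1-en-1-yl]-3-methylpent-2-en-4-yn-1-ol | CC1=C(C#C/C(C)=C/CO)C(C)(C)C[C@H](O[Si](C)(C)C(C)(C)C)C1 | intermediate
22 | (1R)-4-[(3E)-5-hydroxy-3-methylpent-3-en-1-yn-1-yl]-3,5,5-trimethylcyclohex-3-en-1-ol | CC1=C(C#C/C(C)=C/CO)C(C)(C)C[C@H](O)C1 | intermediate
23 | {(2E)-5-[(4R)-4-hydroxy-2,6,6-trimethylcyclohex-1-en-1-yl]-3-methylpent-2-en-4-yn-1-yl}triphenylphosphonium bromide | CC1=C(C#C/C(C)=C/C[P+](c2ccccc2)(c2ccccc2)c2ccccc2)C(C)(C)C[C@H](O)C1.[Br-] | intermediate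
24 | (2E,4E,6E)-2,7-dimethylocta-2,4,6-trienedial | O=C/C(C)=C/C=C/C=C(C)/C=O | starting material
25 | ylide of 23 | CC1=C(C#C/C(C)=C/[CH-][P+](c2ccccc2)(c2ccccc2)c2ccccc2)C(C)(C)C[C@H](O)C1 | intermediate (not isolated)
26 | (2E,4E,6E,8E,10E)-13-[(4R)-4-hydroxy-2,6,6-trimethylcyclohex-1-en-1-yl]-2,7,11-trimethyltrideca-2,4,6,8,10-pentaen-12-ynal | CC1=C(C#C/C(C)=C/C=C/C(C)=C/C=C/C=C(C)/C=O)C(C)(C)C[C@H](O)C1 | intermediate
27 | (2E,4E,6E,8E,10E)-13-[(4R)-4-hydroxy-2,6,6-trimethylcyclohex-1-en-1-yl]-2,7,11-trimethyltrideca-2,4,6,8,10-pentaen-12-yn-1-ol | CC1=C(C#C/C(C)=C/C=C/C(C)=C/C=C/C=C(C)/CO)C(C)(C)C[C@H](O)C1 | intermediate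
28 | {(2E,4E,6E,8E,10E)-13-[(4R)-4-hydroxy-2,6,6-trimethylcyclohex-1-en-1-yl]-2,7,11-trimethyltrideca-2,4,6,8,10-pentaen-12-yn-1-yl}triphenylphosphonium bromide | CC1=C(C#C/C(C)=C/C=C/C(C)=C/C=C/C=C(C)/C[P+](c2ccccc2)(c2ccccc2)c2ccccc2)C(C)(C)C[C@H](O)C1.[Br-] | intermediate
29 | ylide of 28 | CC1=C(C#C/C(C)=C/C=C/C(C)=C/C=C/C=C(C)/[CH-][P+](c2ccccc2)(c2ccccc2)c2ccccc2)C(C)(C)C[C@H](O)C1 | intermediate (not isolated)
30 | (3S,5S,6S,3'R)-7',8'-didehydro-5,6-dihydro-β,β-carotene-3,5,6,3'-tetrol | CC1=C(C#C/C(C)=C/C=C/C(C)=C/C=C/C=C(C)/C=C/C=C(C)/C=C/[C@]2(O)C(C)(C)C[C@H](O)C[C@]2(C)O)C(C)(C)C[C@H](O)C1 | target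

**Count and risks**

Total step count: 18. Longest linear sequence: 10 steps (steps 1 to 9, then step 18).

Steps most likely to fail:

1. Step 2. Both new bonds end at fully substituted carbons, so the cycloaddition may stall, or it may divert to O-attack (a cyclic nitronate) or to open-chain Michael adducts that lose the tertiary silyloxy group. Fallback, from 1 and 4 back to 6: the dianion of pentane-2,4-dione 1 (NaH, then n-BuLi, THF, 0 °C) adds through its terminal carbon to nitroalkene 4 (Michael addition) to give 6,6-dimethyl-7-nitroheptane-2,4-dione F1. A catalytic amine base (DBU, THF, 0 °C) then closes the ring by an intramolecular Henry reaction to rac-5-hydroxy-3,3,5-trimethyl-4-nitrocyclohexan-1-one F2. Silylation of the tertiary hydroxyl (Et3SiOTf, 2,6-lutidine, CH2Cl2, −78 °C) returns compound 6.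

2. Step 3. The nitronate may form slowly at the hindered CH, or it may expel the neighbouring silyloxy group by β-elimination before it is oxidized. Fallback, from 6 back to 8, by a reductive instead of an oxidative route: SnCl2, PhSH and Et3N in MeCN reduce the nitro group to rac-4-(hydroxyimino)-3,3,5-trimethyl-5-(triethylsilyloxy)cyclohexan-1-one F3 without passing through a free nitronate. Buffered aqueous TiCl3 (NH4OAc, THF) then cleaves the N–O bond and the imine hydrolyses to dione 8.

3. Step 4. The two flanks of the C4 carbonyl are nearly mirror images, so the enzyme may fail to tell the enantiomers apart or may deliver hydride under substrate control. Fallback, from 8 back to 10, by chemical reduction and classical resolution: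
   - HF·pyridine (THF, 0 °C) gives rac-2-hydroxy-2,6,6-trimethylcyclohexane-1,4-dione F4.
   - Chelation-controlled syn reduction (Et2BOMe, NaBH4, THF/MeOH, −78 °C; Narasaka–Prasad) gives rac-cis-2,4-dihydroxy-2,6,6-trimethylcyclohexan-1-one F5.
   - Esterification of the secondary hydroxyl with (S)-O-methylmandelic acid (DCC, DMAP) and chromatographic separation of the two diastereomers give (1S,3S)-3-hydroxy-3,5,5-trimethyl-4-oxocyclohexyl (2S)-methoxy(phenyl)acetate F6.
   - Methanolysis (K2CO3, MeOH) frees (2S,4S)-2,4-dihydroxy-2,6,6-trimethylcyclohexan-1-one F7.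
   - Bis-silylation (Et3SiOTf, 2,6-lutidine) gives compound 10.

**Further compounds**

F1 | step 2 | 6,6-dimethyl-7-nitroheptane-2,4-dione | CC(=O)CC(=O)CC(C)(C)C[N+](=O)[O-]
F2 | step 2 | rac-5-hydroxy-3,3,5-trimethyl-4-nitrocyclohexan-1-one | O=C1CC(C)(C)C([N+](=O)[O-])C(C)(O)C1
F3 | step 3 | rac-4-(hydroxyimino)-3,3,5-trimethyl-5-(triethylsilyloxy)cyclohexan-1-one | CC[Si](CC)(CC)OC1(C)CC(=O)CC(C)(C)C1=NO
F4 | step 4 | rac-2-hydroxy-2,6,6-trimethylcyclohexane-1,4-dione | O=C1CC(C)(C)C(=O)C(C)(O)C1
F5 | step 4 | rac-cis-2,4-dihydroxy-2,6,6-trimethylcyclohexan-1-one (racemate, one enantiomer drawn) | O=C1C(C)(C)C[C@H](O)C[C@]1(C)O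
F6 | step 4 | (1S,3S)-3-hydroxy-3,5,5-trimethyl-4-oxocyclohexyl (2S)-methoxy(phenyl)acetate | O=C1C(C)(C)C[C@H](OC(=O)[C@@H](OC)c2ccccc2)C[C@]1(C)O
F7 | step 4 | (2S,4S)-2,4-dihydroxy-2,6,6-trimethylcyclohexan-1-one | O=C1C(C)(C)C[C@H](O)C[C@]1(C)O
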